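From the earliest cedar reading on, we reckon against the substrate left and not against the target and other capture product made, because those two together stand at 9.70% while 39.2% of the substrate has gone.

common to all: substrate 46 mM
- cedar: first nucleophile 0.80 equiv; second nucleophile 1.8 equiv; the very flask that is asked about, followed so far
- larch: first nucleophile 0.80 equiv; second nucleophile 3.6 equiv; run made earlier
- flask: first nucleophile 0.800 equiv; second nucleophile 1.80 equiv; time 3.0 d

cedar run (percent of the substrate charged)

| time / h | target / % | other capture product / % | substrate / % |
|---|---|---|---|
| 5.00 | 5.6 | 4.1 | 60.8 |
| 12.0 | 5.4 | 5.9 | 25.9 |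
| 25.0 | 4.3 | 7.2 | 5.1 |
| 40.0 | 6.5 | 8.6 | 0.5 |

larch run (percent of the substrate charged)

| time / d | target / % | other capture product / % | substrate / % |
|---|---|---|---|
| 0.417 | 4.7 | 11.1 | 33.1 |
| 1.04 | 5.1 | 17.5 | 6.7 |
| 2.08 | 4.5 | 17.0 | 0 |
| 3.00 | 4.3 | 14.3 | 0 |

(standard deviation of a reading: 1 percentage point)

- a reading or a percentage of target counts all its forms, free or not

* ratio of target to other capture product at 1.0 h
* ratio of target to other capture product at 3.0 d
* which of target and other capture product there is more of at 3.0 d

The last cedar reading gives 8.64% of other capture product per substrate gone; we call this quotient, other capture product over the fraction of substrate gone, the capture share, a product selectivity in the usual sense.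

1. Time. The cedar substrate readings give a decay constant of 0.124 h⁻¹, so we reckon 0.0133% left at 3.0 d and 8.64% of other capture product. The cedar target readings average 5.45%, so our ratio is 0.631, with other capture product ahead.

2. Early time. The first cedar reading leaves 9.47% gone at 1.0 h if the decay is taken as steady, which makes 0.818% of other capture product, against a scatter of 1 percentage point. The cedar ratio reads 1.37 at the first reading and 0.756 at the last, so we commit to a ratio above the first of these at 1.0 h.

3. Second nucleophile. Doubling its charge should double the share, and the larch reading at 1.04 d gives 18.8%, about twice the cedar value. Halving the charge should therefore give 4.32%.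

The forecast gave 2 and 0.62 with other capture product ahead, calling that product “second-order-like in that nucleophile”.

The flask gives 2.40 and 0.594, with 5.08% of target, idle adduct counted, and 8.55% of other capture product.

    substrate → intermediate (k = 2.60 × 10⁻⁵ s⁻¹)
    first nucleophile + intermediate → target (k = 0.0667 L mol⁻¹ s⁻¹)
    second nucleophile + intermediate → other capture product (k = 0.0104 L mol⁻¹ s⁻¹)
    intermediate → solvolysis product (k = 0.00547 s⁻¹)
    substrate + target → side product (k = 0.0139 L mol⁻¹ s⁻¹)
    first nucleophile + target ⇌ idle adduct, settled at all times (K = 170 L mol⁻¹)

In the flask at 0.254 d, the intermediate has a half-life of 0.035 h by the path to solvolysis product and 0.097 h by the path to target, so solvolysis uses it 2.8 times as fast. The amounts in the flask put the capture share at 8.55% at 3.0 d. For the flask with half the second nucleophile, the halved share 4.32% and the target of the flask give a ratio of 1.18, and that flask stands at 1.17.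

(The data were generated by integration for an exercise.)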